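## Retrosynthetic overview

- The exocyclic methylene comes last, by decarboxylative methylenation of an α-carboxy lactone.
- The cis-fused γ-lactone is closed by acid-mediated displacement of an oxygen bridge by an endo carboxylic acid (inversion at the lactone carbinol carbon); the bridge oxygen stays behind as the ring secondary alcohol.
- The side chain comes from exo alkynylation of a bicyclic ketone and ester-directed alkyne hydration; the (R)-2-methylbutanoate sits on an axial alcohol made by enolate hydroxylation.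
- The 8-oxabicyclo[3.2.1]octane core comes from a furan-3-ylmalonate and a siloxyvinyl diazoacetate: dirhodium-catalysed cyclopropanation/Cope rearrangement builds the seven-membered carbocycle and the oxygen bridge in one operation.
- Ring order: transient cyclopropane, then carbocycle plus oxygen bridge together, then the γ-lactone at the cost of the bridge.

One calibration run settles which enantiomer of Rh2(PTAD)4 delivers the (1R,5R) adduct drawn.

Locants of the bicyclic compounds follow 8-oxabicyclo[3.2.1]octane numbering (C1 and C5 bridgeheads, O8 the bridge); "exo" means syn to O8.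

## Route

Step 1
Reactants: 1 3-bromofuran; 2 di-tert-butyl malonate
Product: 3 di-tert-butyl 2-(furan-3-yl)propanedioate
Conditions: Pd(dba)2 (2 mol%), P(tBu)3 (4 mol%), NaH, THF, 70 °C
Reagents that add atoms: none
Why: Palladium-catalysed α-arylation of a malonate enolate with a heteroaryl bromide (Hartwig–Buchwald type); no stereocentre is formed.

Step 2
Reactants: 4 benzyl 3-oxobutanoate
Product: 5 benzyl 2-diazo-3-oxobutanoate
Conditions: p-ABSA, Et3N, MeCN, 0 °C → rt
Reagents that add atoms: 4-acetamidobenzenesulfonyl azide (p-ABSA), CC(=O)Nc1ccc(cc1)S(=O)(=O)N=[N+]=[N-]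
Why: Regitz diazo transfer to the activated methylene of a β-keto ester; no stereocentre.

Step 3
Reactants: 5 benzyl 2-diazo-3-oxobutanoate
Product: 6 benzyl 3-[(tert-butyldimethylsilyl)oxy]-2-diazobut-3-enoate
Conditions: TBSOTf, Et3N, CH2Cl2, 0 °C
Reagents that add atoms: tert-butyldimethylsilyl trifluoromethanesulfonate (TBSOTf), CC(C)(C)[Si](C)(C)OS(=O)(=O)C(F)(F)F
Why: Soft enolisation and O-silylation of the methyl ketone gives the siloxyvinyl diazoacetate; no stereocentre.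

Step 4
Reactants: 3 di-tert-butyl 2-(furan-3-yl)propanedioate; 6 benzyl 3-[(tert-butyldimethylsilyl)oxy]-2-diazobut-3-enoate
Product: 8 benzyl (1R,5R)-3-[(tert-butyldimethylsilyl)oxy]-6-(1,3-di-tert-butoxy-1,3-dioxopropan-2-yl)-8-oxabicyclo[3.2.1]octa-2,6-diene-2-carboxylate, via divinylcyclopropane 7 (not isolated)
Conditions: Rh2(PTAD)4 (1 mol%, the enantiomer that gives the drawn configuration), slow addition of 6, 2,2-dimethylbutane, −20 °C → rt
Reagents that add atoms: none
Why: Dirhodium-catalysed nitrogen loss and cyclopropanation of the unsubstituted, less hindered C4=C5 bond of the furan gives the cis-divinylcyclopropane, whose boat Cope rearrangement (Davies tandem cyclopropanation/Cope, a formal (4+3) cycloaddition) forms the carbocycle and the oxygen bridge together; the chiral catalyst selects the furan face and so sets both bridgeheads (1R,5R), and attack at the unsubstituted bond puts the ester-bearing carbon next to C1, remote from the malonyl group.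

Step 5
Reactants: 8 benzyl (1R,5R)-3-[(tert-butyldimethylsilyl)oxy]-6-(1,3-di-tert-butoxy-1,3-dioxopropan-2-yl)-8-oxabicyclo[3.2.1]octa-2,6-diene-2-carboxylate
Product: 10 benzyl (1R,2S,5R)-6-(1,3-di-tert-butoxy-1,3-dioxopropan-2-yl)-2-methyl-3-oxo-8-oxabicyclo[3.2.1]oct-6-ene-2-carboxylate, via cesium enolate 9 (not isolated)
Conditions: CsF (1.05 equiv), MeI, DMF, 0 °C → rt
Reagents that add atoms: iodomethane, CI
Why: Fluoride cleaves the silyl enol ether to the β-keto ester enolate, which is C-methylated between the two carbonyl groups from the exo face (enolate alkylation); this quaternary centre is reset in step 6.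

Step 6
Reactants: 10 benzyl (1R,2S,5R)-6-(1,3-di-tert-butoxy-1,3-dioxopropan-2-yl)-2-methyl-3-oxo-8-oxabicyclo[3.2.1]oct-6-ene-2-carboxylate
Product: 12 di-tert-butyl 2-[(1R,2S,5R,6S)-2-methyl-3-oxo-8-oxabicyclo[3.2.1]octan-6-yl]propanedioate, via keto acid 11 (not isolated)
Conditions: H2 (1 atm), Pd/C, EtOAc, rt; then 50 °C, Et3N (cat.)
Reagents that add atoms: none
Why: Hydrogenolysis of the benzyl ester gives the β-keto acid, which decarboxylates on warming, while H2 adds to the ring alkene from the exo face so the malonyl group ends endo (6S); protonation and equilibration leave the C2 methyl equatorial, anti to the bridge (2S).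

Step 7
Reactants: 12 di-tert-butyl 2-[(1R,2S,5R,6S)-2-methyl-3-oxo-8-oxabicyclo[3.2.1]octan-6-yl]propanedioate
Product: 14 di-tert-butyl 2-[(1R,2S,4S,5S,6S)-4-hydroxy-2-methyl-3-oxo-8-oxabicyclo[3.2.1]octan-6-yl]propanedioate, via disodium dianion 13 (not isolated)
Conditions: NaN(SiMe3)2 (2.2 equiv), THF, −78 °C; 2-(benzenesulfonyl)-3-phenyloxaziridine (1.1 equiv); NH4Cl (aq)
Reagents that add atoms: 2-(benzenesulfonyl)-3-phenyloxaziridine, O=S(=O)(N1OC1c1ccccc1)c1ccccc1
Why: After the first equivalent of base has taken the malonate proton, kinetic deprotonation occurs at the C4 methylene and not at the methyl-bearing C2, and oxygen transfer (Davis enolate hydroxylation) comes from the open exo face, giving the axial 4S alcohol cis to the oxygen bridge.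

Step 8
Reactants: 14 di-tert-butyl 2-[(1R,2S,4S,5S,6S)-4-hydroxy-2-methyl-3-oxo-8-oxabicyclo[3.2.1]octan-6-yl]propanedioate; 15 (2R)-2-methylbutanoic acid
Product: 16 di-tert-butyl 2-[(1R,2S,4S,5S,6S)-2-methyl-4-{[(2R)-2-methylbutanoyl]oxy}-3-oxo-8-oxabicyclo[3.2.1]octan-6-yl]propanedioate
Conditions: DCC, DMAP (cat.), CH2Cl2, 0 °C → rt
Reagents that add atoms: none
Why: Steglich esterification of the exo-facing secondary α-ketol, with retention at the carbinol carbon and at the acid's stereocentre.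

Step 9
Reactants: 16 di-tert-butyl 2-[(1R,2S,4S,5S,6S)-2-methyl-4-{[(2R)-2-methylbutanoyl]oxy}-3-oxo-8-oxabicyclo[3.2.1]octan-6-yl]propanedioate; 17 (2R)-but-3-yn-2-ol
Product: 19 di-tert-butyl 2-[(1R,2S,3R,4S,5S,6S)-3-hydroxy-3-[(3R)-3-hydroxybut-1-yn-1-yl]-2-methyl-4-{[(2R)-2-methylbutanoyl]oxy}-8-oxabicyclo[3.2.1]octan-6-yl]propanedioate, via dilithio alkynolate 18 (not isolated)
Conditions: 17 (3 equiv), n-BuLi (6 equiv), THF, −78 → −20 °C; then 16, −78 °C; NH4Cl (aq)
Reagents that add atoms: none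
Why: 1,2-Addition of the lithium acetylide to the activated α-acyloxy ketone occurs from the exo face, because the endo face is blocked by the two-carbon bridge and its endo malonyl group, giving the 3R carbinol whose axial OH is trans-diaxial to the ester (no acyl migration possible); the carbinol centre of 17 is carried through unchanged.

Step 10
Reactants: 19 di-tert-butyl 2-[(1R,2S,3R,4S,5S,6S)-3-hydroxy-3-[(3R)-3-hydroxybut-1-yn-1-yl]-2-methyl-4-{[(2R)-2-methylbutanoyl]oxy}-8-oxabicyclo[3.2.1]octan-6-yl]propanedioate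
Product: 20 di-tert-butyl 2-[(1R,2S,3S,4S,5S,6S)-3-hydroxy-3-[(3R)-3-hydroxybutanoyl]-2-methyl-4-{[(2R)-2-methylbutanoyl]oxy}-8-oxabicyclo[3.2.1]octan-6-yl]propanedioate
Conditions: Ph3PAuNTf2 (5 mol%), 1,4-dioxane/H2O (10:1), rt
Reagents that add atoms: water, O
Why: Proposed new method: the cationic gold catalyst activates the alkyne and the carbonyl oxygen of the gauche C4 ester attacks the ring-attached alkyne carbon in a 6-exo-dig mode, so water enters at that carbon and the acyl group returns to the C4 oxygen on hydrolysis, giving the ketone next to C3 with no new stereocentre; the closest known reaction type is the neighbouring-carbonyl-assisted gold-catalysed hydration of propargylic esters.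

Step 11
Reactants: 20 di-tert-butyl 2-[(1R,2S,3S,4S,5S,6S)-3-hydroxy-3-[(3R)-3-hydroxybutanoyl]-2-methyl-4-{[(2R)-2-methylbutanoyl]oxy}-8-oxabicyclo[3.2.1]octan-6-yl]propanedioate
Product: 22 (3aS,5R,6S,7S,8S,8aR)-5,7-dihydroxy-7-[(3R)-3-hydroxybutanoyl]-6-methyl-8-{[(2R)-2-methylbutanoyl]oxy}-2-oxooctahydro-2H-cyclohepta[b]furan-3-carboxylic acid, via malonic diacid 21 (not isolated)
Conditions: TFA/CH2Cl2 (1:3), 0 °C → rt; evaporate; TfOH (0.3 equiv), (CF3)2CHOH, 0 °C → rt
Reagents that add atoms: none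
Why: Proposed new method: TFA removes both tert-butyl groups, and in a strongly acidic, non-nucleophilic ionising medium the protonated oxygen bridge is displaced at C5 by the endo carboxylic acid, which sits antiperiplanar to the C5–O8 bond, in a 5-exo SN2 lactonisation with inversion at C5 (cis-fused γ-lactone) while the bridge oxygen stays on C1 with retention as the free secondary alcohol; the closest known reaction type is the acid-mediated opening of 7-oxanorbornane and 8-oxabicyclo[3.2.1]octane bridges with neighbouring-group participation.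

Step 12
Reactants: 22 (3aS,5R,6S,7S,8S,8aR)-5,7-dihydroxy-7-[(3R)-3-hydroxybutanoyl]-6-methyl-8-{[(2R)-2-methylbutanoyl]oxy}-2-oxooctahydro-2H-cyclohepta[b]furan-3-carboxylic acid
Product: 24 (3aS,5R,6S,7S,8S,8aR)-5,7-dihydroxy-7-[(3R)-3-hydroxybutanoyl]-6-methyl-3-methylidene-2-oxooctahydro-2H-cyclohepta[b]furan-8-yl (2R)-2-methylbutanoate, via Mannich base 23 (not isolated)
Conditions: CH2O (37% aq), Et2NH, THF, rt; then NaOAc, AcOH, 60 °C
Reagents that add atoms: formaldehyde, C=O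
Why: Decarboxylative Mannich methylenation: the malonic half-acid condenses with formaldehyde and diethylamine, and the Mannich base loses CO2 and the amine on warming to give the exocyclic methylene; the mixed C3 centre disappears and no other centre is touched.

## Compound list

1 | 3-bromofuran | Brc1ccoc1 | starting material
2 | di-tert-butyl malonate | CC(C)(C)OC(=O)CC(=O)OC(C)(C)C | starting material
3 | di-tert-butyl 2-(furan-3-yl)propanedioate | CC(C)(C)OC(=O)C(c1ccoc1)C(=O)OC(C)(C)C | intermediate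
4 | benzyl 3-oxobutanoate | CC(=O)CC(=O)OCc1ccccc1 | starting material
5 | benzyl 2-diazo-3-oxobutanoate | CC(=O)C(=[N+]=[N-])C(=O)OCc1ccccc1 | intermediate
6 | benzyl 3-[(tert-butyldimethylsilyl)oxy]-2-diazobut-3-enoate | C=C(O[Si](C)(C)C(C)(C)C)C(=[N+]=[N-])C(=O)OCc1ccccc1 | intermediate
7 | benzyl (1R,5R,6R)-6-{1-[(tert-butyldimethylsilyl)oxy]ethenyl}-4-(1,3-di-tert-butoxy-1,3-dioxopropan-2-yl)-2-oxabicyclo[3.1.0]hex-3-ene-6-carboxylate (siloxyvinyl group endo; not isolated) | O=C(OCc1ccccc1)[C@@]1(C(=C)O[Si](C)(C)C(C)(C)C)[C@@H]2OC=C([C@H]12)C(C(=O)OC(C)(C)C)C(=O)OC(C)(C)C | intermediate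
8 | benzyl (1R,5R)-3-[(tert-butyldimethylsilyl)oxy]-6-(1,3-di-tert-butoxy-1,3-dioxopropan-2-yl)-8-oxabicyclo[3.2.1]octa-2,6-diene-2-carboxylate | O=C(OCc1ccccc1)C1=C(O[Si](C)(C)C(C)(C)C)C[C@H]2O[C@@H]1C=C2C(C(=O)OC(C)(C)C)C(=O)OC(C)(C)C | intermediate
9 | cesium (1R,5R)-2-[(benzyloxy)carbonyl]-6-(1,3-di-tert-butoxy-1,3-dioxopropan-2-yl)-8-oxabicyclo[3.2.1]octa-2,6-dien-3-olate (not isolated) | [Cs+].O=C(OCc1ccccc1)C1=C([O-])C[C@H]2O[C@@H]1C=C2C(C(=O)OC(C)(C)C)C(=O)OC(C)(C)C | intermediate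
10 | benzyl (1R,2S,5R)-6-(1,3-di-tert-butoxy-1,3-dioxopropan-2-yl)-2-methyl-3-oxo-8-oxabicyclo[3.2.1]oct-6-ene-2-carboxylate (methyl exo) | O=C(OCc1ccccc1)[C@]1(C)C(=O)C[C@H]2O[C@@H]1C=C2C(C(=O)OC(C)(C)C)C(=O)OC(C)(C)C | intermediate
11 | (1R,2S,5R,6S)-6-(1,3-di-tert-butoxy-1,3-dioxopropan-2-yl)-2-methyl-3-oxo-8-oxabicyclo[3.2.1]octane-2-carboxylic acid (not isolated) | OC(=O)[C@]1(C)C(=O)C[C@H]2O[C@@H]1C[C@H]2C(C(=O)OC(C)(C)C)C(=O)OC(C)(C)C | intermediate
12 | di-tert-butyl 2-[(1R,2S,5R,6S)-2-methyl-3-oxo-8-oxabicyclo[3.2.1]octan-6-yl]propanedioate (methyl equatorial; malonyl endo) | C[C@@H]1C(=O)C[C@H]2O[C@@H]1C[C@H]2C(C(=O)OC(C)(C)C)C(=O)OC(C)(C)C | intermediate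
13 | disodium salt of 12 (malonate carbanion plus C3–C4 enolate; not isolated) | [Na+].[Na+].C[C@@H]1C([O-])=C[C@H]2O[C@@H]1C[C@H]2[C-](C(=O)OC(C)(C)C)C(=O)OC(C)(C)C | intermediate
14 | di-tert-butyl 2-[(1R,2S,4S,5S,6S)-4-hydroxy-2-methyl-3-oxo-8-oxabicyclo[3.2.1]octan-6-yl]propanedioate (hydroxyl axial, cis to O8) | C[C@@H]1C(=O)[C@@H](O)[C@H]2O[C@@H]1C[C@H]2C(C(=O)OC(C)(C)C)C(=O)OC(C)(C)C | intermediate
15 | (2R)-2-methylbutanoic acid | CC[C@@H](C)C(O)=O | starting material
16 | di-tert-butyl 2-[(1R,2S,4S,5S,6S)-2-methyl-4-{[(2R)-2-methylbutanoyl]oxy}-3-oxo-8-oxabicyclo[3.2.1]octan-6-yl]propanedioate | C[C@@H]1C(=O)[C@@H](OC(=O)[C@H](C)CC)[C@H]2O[C@@H]1C[C@H]2C(C(=O)OC(C)(C)C)C(=O)OC(C)(C)C | intermediate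
17 | (2R)-but-3-yn-2-ol | C#C[C@@H](C)O | starting material
18 | dilithium salt of (2R)-but-3-yn-2-ol (alkoxide plus acetylide; not isolated) | [Li+].[Li+].[C-]#C[C@@H](C)[O-] | intermediate
19 | di-tert-butyl 2-[(1R,2S,3R,4S,5S,6S)-3-hydroxy-3-[(3R)-3-hydroxybut-1-yn-1-yl]-2-methyl-4-{[(2R)-2-methylbutanoyl]oxy}-8-oxabicyclo[3.2.1]octan-6-yl]propanedioate | C[C@@H]1[C@@](O)(C#C[C@@H](C)O)[C@@H](OC(=O)[C@H](C)CC)[C@H]2O[C@@H]1C[C@H]2C(C(=O)OC(C)(C)C)C(=O)OC(C)(C)C | intermediate
20 | di-tert-butyl 2-[(1R,2S,3S,4S,5S,6S)-3-hydroxy-3-[(3R)-3-hydroxybutanoyl]-2-methyl-4-{[(2R)-2-methylbutanoyl]oxy}-8-oxabicyclo[3.2.1]octan-6-yl]propanedioate | C[C@@H]1[C@@](O)(C(=O)C[C@@H](C)O)[C@@H](OC(=O)[C@H](C)CC)[C@H]2O[C@@H]1C[C@H]2C(C(=O)OC(C)(C)C)C(=O)OC(C)(C)C | intermediate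
21 | 2-[(1R,2S,3S,4S,5S,6S)-3-hydroxy-3-[(3R)-3-hydroxybutanoyl]-2-methyl-4-{[(2R)-2-methylbutanoyl]oxy}-8-oxabicyclo[3.2.1]octan-6-yl]propanedioic acid (not isolated) | C[C@@H]1[C@@](O)(C(=O)C[C@@H](C)O)[C@@H](OC(=O)[C@H](C)CC)[C@H]2O[C@@H]1C[C@H]2C(C(O)=O)C(O)=O | intermediate
22 | (3aS,5R,6S,7S,8S,8aR)-5,7-dihydroxy-7-[(3R)-3-hydroxybutanoyl]-6-methyl-8-{[(2R)-2-methylbutanoyl]oxy}-2-oxooctahydro-2H-cyclohepta[b]furan-3-carboxylic acid (both C3 epimers) | OC(=O)C1C(=O)O[C@@H]2[C@H]1C[C@@H](O)[C@H](C)[C@@](O)(C(=O)C[C@@H](C)O)[C@H]2OC(=O)[C@H](C)CC | intermediate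
23 | (3aS,5R,6S,7S,8S,8aR)-3-[(diethylamino)methyl]-5,7-dihydroxy-7-[(3R)-3-hydroxybutanoyl]-6-methyl-8-{[(2R)-2-methylbutanoyl]oxy}-2-oxooctahydro-2H-cyclohepta[b]furan-3-carboxylic acid (not isolated) | CCN(CC)CC1(C(O)=O)C(=O)O[C@@H]2[C@H]1C[C@@H](O)[C@H](C)[C@@](O)(C(=O)C[C@@H](C)O)[C@H]2OC(=O)[C@H](C)CC | intermediate
24 | (3aS,5R,6S,7S,8S,8aR)-5,7-dihydroxy-7-[(3R)-3-hydroxybutanoyl]-6-methyl-3-methylidene-2-oxooctahydro-2H-cyclohepta[b]furan-8-yl (2R)-2-methylbutanoate | C=C1C(=O)O[C@@H]2[C@H]1C[C@@H](O)[C@H](C)[C@@](O)(C(=O)C[C@@H](C)O)[C@H]2OC(=O)[C@H](C)CC | target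

## Step count

Total steps: 12. Longest linear sequence: 11 (steps 2 to 12, from benzyl 3-oxobutanoate); the branch from 3-bromofuran is 10 steps.

## Three steps most likely to fail

Step 11 (bridge-opening lactonisation). The ether carbon to be attacked is deactivated by the neighbouring acyloxy group, and the carboxyl could instead reach the other bridgehead and form a bridged δ-lactone. The fallback lets an external nucleophile open the bridge at the electronically favoured bridgehead and then corrects both carbons by inversion. It sets out from 20: TFA gives diacid 21, and Me2BBr (CH2Cl2, −78 → 0 °C) delivers bromide with inversion to the unhindered bridgehead C1, leaving the old bridge oxygen on C5, to give 2-[(1S,2S,3S,4S,5R,6S)-6-bromo-2,4-dihydroxy-4-[(3R)-3-hydroxybutanoyl]-5-methyl-3-{[(2R)-2-methylbutanoyl]oxy}cycloheptyl]propanedioic acid F4. Mitsunobu lactonisation (PPh3, DIAD, THF) of the ring secondary alcohol with one malonic carboxyl inverts that carbon and gives the cis-fused (3aS,5S,6R,7S,8S,8aR)-5-bromo-7-hydroxy-7-[(3R)-3-hydroxybutanoyl]-6-methyl-8-{[(2R)-2-methylbutanoyl]oxy}-2-oxooctahydro-2H-cyclohepta[b]furan-3-carboxylic acid F5. Displacement of bromide with CsOCHO (18-crown-6, DMF) inverts the second carbon and gives the (3aS,5R,6S,7S,8S,8aR)-5-(formyloxy) analogue F6, and KHCO3 in MeOH removes the formyl group to come back to the route at 22.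

Step 4 (cyclopropanation/Cope). The bulky malonyl group on the furan may erode rate, regioselectivity for the unsubstituted furan bond, or enantioselectivity. The fallback moves the malonate coupling behind the ring construction. It sets out from 1 and 6: the same dirhodium-catalysed reaction is run on 3-bromofuran itself, whose substituent is small and deactivates the substituted bond, to give benzyl (1R,5R)-6-bromo-3-[(tert-butyldimethylsilyl)oxy]-8-oxabicyclo[3.2.1]octa-2,6-diene-2-carboxylate F1. Palladium-catalysed coupling of this vinyl bromide with the sodium enolate of 2 (Pd(dba)2, P(tBu)3, NaH, THF, 60 °C) comes back to the route at 8.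

Step 10 (alkyne hydration). The tertiary propargylic alcohol could undergo Meyer–Schuster rearrangement, or water could add at the wrong alkyne carbon if ester participation is slow. The fallback fixes regiochemistry by ynone polarity instead of a neighbouring group. It sets out from 19: MnO2 (CH2Cl2, rt) oxidises only the secondary propargylic alcohol to di-tert-butyl 2-[(1R,2S,3R,4S,5S,6S)-3-hydroxy-2-methyl-4-{[(2R)-2-methylbutanoyl]oxy}-3-(3-oxobut-1-yn-1-yl)-8-oxabicyclo[3.2.1]octan-6-yl]propanedioate F2. Amine-mediated conjugate hydration (Et2NH, then aqueous AcOH) can place oxygen only β to the new ketone, on the ring-attached carbon, giving di-tert-butyl 2-[(1R,2S,3S,4S,5S,6S)-3-hydroxy-2-methyl-4-{[(2R)-2-methylbutanoyl]oxy}-3-(3-oxobutanoyl)-8-oxabicyclo[3.2.1]octan-6-yl]propanedioate F3. Hydrogenation of the unhindered methyl ketone with RuCl2[(R)-BINAP] (H2, MeOH) restores the 3R carbinol and comes back to the route at 20.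

## Further compounds

F1 | step 4 | benzyl (1R,5R)-6-bromo-3-[(tert-butyldimethylsilyl)oxy]-8-oxabicyclo[3.2.1]octa-2,6-diene-2-carboxylate | O=C(OCc1ccccc1)C1=C(O[Si](C)(C)C(C)(C)C)C[C@H]2O[C@@H]1C=C2Br
F2 | step 10 | di-tert-butyl 2-[(1R,2S,3R,4S,5S,6S)-3-hydroxy-2-methyl-4-{[(2R)-2-methylbutanoyl]oxy}-3-(3-oxobut-1-yn-1-yl)-8-oxabicyclo[3.2.1]octan-6-yl]propanedioate | C[C@@H]1[C@@](O)(C#CC(C)=O)[C@@H](OC(=O)[C@H](C)CC)[C@H]2O[C@@H]1C[C@H]2C(C(=O)OC(C)(C)C)C(=O)OC(C)(C)C
F3 | step 10 | di-tert-butyl 2-[(1R,2S,3S,4S,5S,6S)-3-hydroxy-2-methyl-4-{[(2R)-2-methylbutanoyl]oxy}-3-(3-oxobutanoyl)-8-oxabicyclo[3.2.1]octan-6-yl]propanedioate | C[C@@H]1[C@@](O)(C(=O)CC(C)=O)[C@@H](OC(=O)[C@H](C)CC)[C@H]2O[C@@H]1C[C@H]2C(C(=O)OC(C)(C)C)C(=O)OC(C)(C)C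
F4 | step 11 | 2-[(1S,2S,3S,4S,5R,6S)-6-bromo-2,4-dihydroxy-4-[(3R)-3-hydroxybutanoyl]-5-methyl-3-{[(2R)-2-methylbutanoyl]oxy}cycloheptyl]propanedioic acid | OC(=O)C(C(O)=O)[C@@H]1C[C@H](Br)[C@H](C)[C@@](O)(C(=O)C[C@@H](C)O)[C@@H](OC(=O)[C@H](C)CC)[C@H]1O
F5 | step 11 | (3aS,5S,6R,7S,8S,8aR)-5-bromo-7-hydroxy-7-[(3R)-3-hydroxybutanoyl]-6-methyl-8-{[(2R)-2-methylbutanoyl]oxy}-2-oxooctahydro-2H-cyclohepta[b]furan-3-carboxylic acid | OC(=O)C1C(=O)O[C@@H]2[C@H]1C[C@H](Br)[C@H](C)[C@@](O)(C(=O)C[C@@H](C)O)[C@H]2OC(=O)[C@H](C)CC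
F6 | step 11 | (3aS,5R,6S,7S,8S,8aR)-5-(formyloxy)-7-hydroxy-7-[(3R)-3-hydroxybutanoyl]-6-methyl-8-{[(2R)-2-methylbutanoyl]oxy}-2-oxooctahydro-2H-cyclohepta[b]furan-3-carboxylic acid | OC(=O)C1C(=O)O[C@@H]2[C@H]1C[C@@H](OC=O)[C@H](C)[C@@](O)(C(=O)C[C@@H](C)O)[C@H]2OC(=O)[C@H](C)CC
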